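I could not see the reagent in either run, since the readings follow bis adduct and nothing else, so I had to infer its fate from the shape of two curves.

| setting | eta | zeta | flask |
|---|---|---|---|
| substrate | 0.072 M | 0.072 M | 0.072 M |
| reagent | 1.8 equiv | 3.6 equiv | 1.80 equiv |
| temperature | 25 °C | 25 °C | 25 °C |
| remark | the very flask that is asked about, followed so far | run made earlier |  |
| time |  |  | 5.0 h |

- eta (time / min: bis adduct / %): 15.0: 5.3; 25.0: 7.1; 40.0: 8.0; 60.0: 8.6; 120: 10.3; 180: 10.9
- zeta (time / min: bis adduct / %): 1.00: 0.7; 1.50: 1.3; 2.50: 2.2; 4.00: 3.4; 8.00: 6.7; 12.0: 8.1

(scatter of a reading: 0.3 percentage points)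

* bis adduct, in percent of the substrate first charged, at 5.0 h
* the remedy with the largest gain of bis adduct, or "none" below 2 percentage points (autumn / spring / dusk / midnight / none)
* bis adduct present, with what was taken out counted in, in percent of the substrate first charged, after spring
* bis adduct present, with what was taken out counted in, in percent of the substrate first charged, after midnight

- autumn: change nothing and wait 5.0 h more
- spring: at 5.0 h raise the temperature by 15 K, then wait 5.0 h
- dusk: at 5.0 h add reagent, 100% of the amount charged, then wait 5.0 h
- midnight: at 5.0 h take out 90% of the bis adduct then present, then wait 5.0 h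

- what is taken out of bis adduct is counted as made
- the earlier runs do not show what temperature does; that part of a forecast is a guess
- additions bring no volume worth counting

Eta and zeta differ in the reagent charge, zeta holding twice as much. Over nearly the same level of bis adduct, eta gained 1.5 percentage points between 25.0 min and 60.0 min, while zeta gained 1.4 points between 8.00 min and 12.0 min. As a reading, with 0.3 points on each value, that makes zeta faster per minute by a factor of 8.17, more than the factor in the charge. So I judged that the level of bis adduct was not the brake, and that eta's reagent had been worn down by something unseen.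

I took eta's charge of reagent to work once, and I reckoned what it is worth. Eta's last gain was 0.6 points in the interval from 120 min to 180 min, and carrying that pace forward I estimated 12.1% at 5.0 h. Dividing by the charge gives the yield per charge, the bis adduct that one equivalent of reagent leaves behind in 5.0 h at this substrate charge and temperature, 6.72% of the substrate. A second charge in dusk should therefore gain 12 points, so I chose dusk.

The forecast gave 11.5% now, 12.7% after spring and 20.5% after midnight, and chose midnight, on the ground that “The stall seems tied to the product itself”.

The flask gave 12.0% at 5.0 h. The best remedy was dusk, gaining 11 points, and the counted bis adduct was 12.6% after spring and 12.9% after midnight.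

    substrate + reagent → first product + by-product (k = 0.00783 L mol⁻¹ s⁻¹, Ea = 45.0 kJ mol⁻¹)
    reagent + first product → bis adduct + by-product (k = 0.0106 L mol⁻¹ s⁻¹, Ea = 48.0 kJ mol⁻¹)
    reagent + bis adduct → tris adduct + by-product (k = 0.00995 L mol⁻¹ s⁻¹, Ea = 45.0 kJ mol⁻¹)
    reagent + tris adduct → tetra adduct + by-product (k = 0.0189 L mol⁻¹ s⁻¹, Ea = 70.0 kJ mol⁻¹)
    2 reagent → self-condensation product (k = 0.0136 L mol⁻¹ s⁻¹, Ea = 71.0 kJ mol⁻¹)
    2 substrate → homo dimer (k = 2.16 × 10⁻⁵ L mol⁻¹ s⁻¹, Ea = 86.0 kJ mol⁻¹)
    reagent ⇌ dormant form (K = 1.42, k = 2.74 × 10⁻⁴ s⁻¹, Ea = 98.0 kJ mol⁻¹, ΔH = −49.0 kJ mol⁻¹)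
    (constants at 25 °C)

We parted on midnight, which gained 0.91 points. At 300 min this flask still had 0.295% of its reagent free, the limiting reagent, with 0.00159 M of dormant form beside it, and 52.6% of its substrate free. The yield per charge had promised 12 points for dusk, and 11 points came. For the neighbour flask with 0.450 equiv it gives 3.02%, and that run stands at 3.71% at 5.0 h. Part of this flask's reagent went to self-condensation product, one cause among others of its low bis adduct: at 5.0 h the same flask without that path reached 25.0%, where this flask stood at 12.0%.

(The readings were generated by integration on assumed constants, noise included.)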